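**Assumptions.** Stereochemistry is read from the SMILES: 1′ = CH–Ph (R), 2′ = CH–prenyl (S), 6′ = CH–C(=O)Ar (R), so Ph and prenyl are cis and the aroyl group is trans to Ph. The BOX ligand antipode in step 2 cannot be predicted with confidence and must be assigned experimentally; the route is written for the (1R,6R) series.

## Retrosynthetic overview

1. Target ⇒ ester 8 + lithiated tris-MOM phloroglucinol (acyl substitution). The phloroglucinol ring is attached intact, last.
2. Ester 8 ⇒ enone 6 by reductive 1,3-transposition through an allylic diazene, which delivers H to C-2′ anti to Ph (prenyl cis to Ph).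
3. Enone 6 ⇒ vinylogous ester 4 + a prenyl nucleophile (Stork–Danheiser addition/transposition).
4. Vinylogous ester 4 ⇒ σ-symmetric bis-enol ether 2 + "Ph⁺", by an enantioselective arylation of one of two enantiotopic enol ethers. This is the key step and fixes C-1′/C-6′.
5. Bis-enol ether 2 ⇒ 3,5-dimethoxy-4-methylbenzoic acid by Birch reduction. No ring is built: the cyclohexene is the dearomatised benzoate ring.

## Route

**Step 1**
Reactants: 1, 3,5-dimethoxy-4-methylbenzoic acid
Product: 2, methyl 3,5-dimethoxy-4-methylcyclohexa-2,5-diene-1-carboxylate (cis/trans mixture at C1/C4; both isomers are σ-symmetric and achiral)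
Conditions: Li (3 equiv), NH3(l)/THF, −78 °C; solid NH4Cl; evaporate NH3; then K2CO3, MeI, DMF, 0 °C→rt (one pot; use 2 promptly, cold, under Ar)
Reagents that add atoms: iodomethane, CI
Why: Birch reduction, in which the carboxylate directs protonation to the ipso and para carbons so both OMe-bearing carbons remain as enol ethers; esterifying the carboxylate with MeI avoids acid that would hydrolyse them, and no surviving stereocentre is set.

**Step 2 (key step)**
Reactants: 2, methyl 3,5-dimethoxy-4-methylcyclohexa-2,5-diene-1-carboxylate; 3, diphenyliodonium triflate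
Product: 4, methyl (1R,6R)-3-methoxy-4-methyl-5-oxo-6-phenylcyclohex-3-ene-1-carboxylate (Ph trans to CO2Me)
Conditions: 3 (1.0 equiv), CuOTf·½PhMe (10 mol %), t-Bu-BOX (12 mol %, antipode giving 1R,6R), 2,6-di-tert-butylpyridine, CH2Cl2, −30 °C; then PPTS (cat.), MeOH, rt
Reagents that add atoms: diphenyliodonium triflate (phenyl), c1ccc(cc1)[I+]c1ccccc1.[O-]S(=O)(=O)C(F)(F)F; methanol, CO (may exchange the enol-ether OMe during equilibration)
Why: Proposed new method: a chiral BOX–Cu(III)–Ph electrophile attacks the nucleophilic β-carbon of one of the two enantiotopic methyl enol ethers, anti to the CO2Me group, giving an oxocarbenium that collapses to the ketone by loss of the O-methyl group, while the untouched enol ether moves into conjugation under PPTS/MeOH to give the less strained vinylogous ester with C=O next to CHPh; catalyst face preference and the substrate's anti bias match for only one alkene, so C-1 and C-6 are fixed together, and later C-6 epimerisation cannot racemise because C-1 is not enolised; the closest known reaction type is the Cu(I)–bisoxazoline-catalysed enantioselective α-arylation of enol silanes with diaryliodonium salts, combined with catalytic desymmetrisation of cyclohexa-2,5-dienes.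

**Step 3**
Reactants: 4, the vinylogous ester; 5, tributyl(3-methylbut-2-en-1-yl)stannane
Product: 6, methyl (1R,2R)-4-methyl-3-(3-methylbut-2-en-1-yl)-5-oxo-2-phenylcyclohex-3-ene-1-carboxylate
Conditions: 5, n-BuLi, THF, −78 °C; anhydrous CeCl3, −78 °C; add 4, −78 °C; then 1 M HCl, THF, 0 °C→rt
Reagents that add atoms: tributyl(prenyl)stannane (prenyl), CCCC[Sn](CCCC)(CCCC)CC=C(C)C; water, O (new enone oxygen)
Why: Stork–Danheiser sequence, in which the weakly basic, ketone-selective allylcerium adds 1,2 to the vinylogous-ester carbonyl through its less substituted terminus (linear prenyl) without touching the ester or enolising the α-phenyl ketone, and dilute acid ionises the tertiary allylic alcohol and hydrolyses the enol ether to the transposed enone; C-1 and C-2 are untouched.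

**Step 4**
Reactants: 6, the enone
Product: 7, the p-toluenesulfonylhydrazone of 6 at C-5 (C=N geometry not important)
Conditions: TsNHNH2 (1.2 equiv), EtOH, cat. AcOH, 50 °C
Reagents that add atoms: p-toluenesulfonyl hydrazide, NNS(=O)(=O)c1ccc(C)cc1
Why: Hydrazone condensation at the only ketone; the β-carbon is fully substituted so conjugate addition does not compete, and the ester and stereocentres are unaffected.

**Step 5**
Reactants: 7, the tosylhydrazone
Product: 8, methyl (1R,5S,6R)-4-methyl-5-(3-methylbut-2-en-1-yl)-6-phenylcyclohex-3-ene-1-carboxylate
Conditions: catecholborane (3 equiv), CHCl3, −10→0 °C; then NaOAc·3H2O, reflux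
Reagents that add atoms: none
Why: Kabalka-type hydrazone reduction followed by allylic diazene (retro-ene) rearrangement, in which hydride adds to C=N anti to the 1,3-related ester (as in cis-selective 1,2-reductions of 5-substituted cyclohexenones), so N sits trans to Ph, and after sulfinate loss the diazene transfers H suprafacially to the prenyl-bearing carbon on that same face; this puts prenyl cis to Ph (5S) and the alkene at its final position.

**Step 6**
Reactants: 9, phloroglucinol
Product: 10, 1,3,5-tris(methoxymethoxy)benzene
Conditions: NaH, MOMCl, DMF, 0 °C→rt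
Reagents that add atoms: chloromethyl methyl ether, COCCl
Why: Exhaustive O-alkylation (Williamson-type acetal formation) gives an acid-labile protected arene that can be lithiated between two OMOM groups.

**Step 7**
Reactants: 8, the ester; 10, 1,3,5-tris(methoxymethoxy)benzene
Product: 11, [(1R,5S,6R)-4-methyl-5-(3-methylbut-2-en-1-yl)-6-phenylcyclohex-3-en-1-yl][2,4,6-tris(methoxymethoxy)phenyl]methanone
Conditions: 10 (3 equiv), n-BuLi, THF, 0 °C, 1 h; add 8, −78→0 °C; NH4Cl (aq); DBU (cat.), CH2Cl2, rt if any C-1 epimer is present
Reagents that add atoms: none beyond 10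
Why: Directed ortho-lithiation followed by acyl substitution, where the di-ortho-substituted aryllithium gives an OMOM-chelated tetrahedral intermediate and a hindered ketone that resists over-addition; C-1 is the only epimerisable centre and its thermodynamic configuration (aroyl and Ph both equatorial, trans) is the required one.

**Step 8**
Reactants: 11, the tris-MOM ketone
Product: 12, (1′R,2′S,6′R)-2-hydroxyisopanduratin A
Conditions: 3 M HCl (aq)/MeOH, 45 °C
Reagents that add atoms: none
Why: Acid-catalysed acetal cleavage of the three aryl MOM ethers; the two trisubstituted alkenes tolerate dilute methanolic HCl, and no stereocentre is affected.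

## Compound list

1 | 3,5-dimethoxy-4-methylbenzoic acid | COc1cc(cc(OC)c1C)C(=O)O | starting material
2 | methyl 3,5-dimethoxy-4-methylcyclohexa-2,5-diene-1-carboxylate | COC(=O)C1C=C(OC)C(C)C(OC)=C1 | intermediate
3 | diphenyliodonium triflate | c1ccc(cc1)[I+]c1ccccc1.[O-]S(=O)(=O)C(F)(F)F | starting material
4 | methyl (1R,6R)-3-methoxy-4-methyl-5-oxo-6-phenylcyclohex-3-ene-1-carboxylate | O=C1C(C)=C(OC)C[C@@H](C(=O)OC)[C@@H]1c1ccccc1 | intermediate
5 | tributyl(3-methylbut-2-en-1-yl)stannane | CCCC[Sn](CCCC)(CCCC)CC=C(C)C | starting material
6 | methyl (1R,2R)-4-methyl-3-(3-methylbut-2-en-1-yl)-5-oxo-2-phenylcyclohex-3-ene-1-carboxylate | CC(C)=CCC1=C(C)C(=O)C[C@@H](C(=O)OC)[C@@H]1c1ccccc1 | intermediate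
7 | tosylhydrazone of 6 | CC(C)=CCC1=C(C)C(=NNS(=O)(=O)c2ccc(C)cc2)C[C@@H](C(=O)OC)[C@@H]1c1ccccc1 | intermediate
8 | methyl (1R,5S,6R)-4-methyl-5-(3-methylbut-2-en-1-yl)-6-phenylcyclohex-3-ene-1-carboxylate | CC(C)=CC[C@@H]1C(C)=CC[C@@H](C(=O)OC)[C@@H]1c1ccccc1 | intermediate
9 | phloroglucinol | Oc1cc(O)cc(O)c1 | starting material
10 | 1,3,5-tris(methoxymethoxy)benzene | COCOc1cc(OCOC)cc(OCOC)c1 | intermediate
11 | [(1R,5S,6R)-4-methyl-5-(3-methylbut-2-en-1-yl)-6-phenylcyclohex-3-en-1-yl][2,4,6-tris(methoxymethoxy)phenyl]methanone | CC(C)=CC[C@@H]1C(C)=CC[C@@H](C(=O)c2c(OCOC)cc(OCOC)cc2OCOC)[C@@H]1c1ccccc1 | intermediate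
12 | (1′R,2′S,6′R)-2-hydroxyisopanduratin A | CC(C)=CC[C@@H]1C(C)=CC[C@@H](C(=O)c2c(O)cc(O)cc2O)[C@@H]1c1ccccc1 | target

## Step count and risks

Total steps: 8. Longest linear sequence: 7 (steps 1, 2, 3, 4, 5, 7, 8).

Steps most likely to fail:

1. **Step 2.** The diene may be oxidised back to the arene by the Cu(III)/iodonium system, the methyl enol ethers may be too unreactive, double arylation may occur, or the ee may be low (the cis/trans isomers of 2 may respond differently). Fallback: hydrolyse 2 to the σ-symmetric 1,3-dione, form the racemic methyl vinylogous ester, install phenyl by Pd-catalysed α′-arylation with PhBr, and obtain the single enantiomer by resolution (chiral-amine salt of the derived acid, or preparative chiral chromatography of 4).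
2. **Step 3.** The prenyl reagent may attack through its substituted terminus (reverse prenyl), or the hindered α-phenyl ketone may enolise. Fallback: add allylmagnesium bromide/CeCl3 (no regiochemical ambiguity), carry the allyl group through steps 4–5, then convert it to prenyl by cross-metathesis with 2-methyl-2-butene (Ru–NHC catalyst) before step 7.
3. **Step 5.** Hydride may add to the hydrazone from the other face, giving the C-2′ epimer. Fallback: Luche reduction of 6 to the allylic alcohol, then Mitsunobu displacement with o-nitrobenzenesulfonylhydrazine (Myers allylic diazene). This installs the diazene with inversion and so gives the opposite C-2′ outcome from the same hydride facial preference.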